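**Retrosynthetic overview**

1. Target 34 ⇐ ene-type chlorination (C6–Cl, C5=C16), C20 oxidation, dihydroxylation of C11=C20, acetylation, and reduction of the C14 and C2 ketones, all on tetracyclic diketone 27.
2. 27 ⇐ transannular oxidative radical cyclisation forming C1–C10 in macrocyclic diketone 26. Enabling feature: C1 lies between the oxygenated carbons C2 and C14 (a latent 2-methyl-1,3-diketone) and C10 is the less substituted end of a latent C10=C11(C20) alkene. C1–C10 is the fusion bond shared by cyclohexane ring A (C1, C10–C14) and the ten-membered carbocycle C1–C10 (an oxocane through the C4–O–C8 bridge), so without it the molecule is a 12-membered oxa-bridged ring (14-membered carbocyclic perimeter).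
3. 26 ⇐ ring-closing metathesis (C10=C11) and Reformatsky union (C1–C2) of pyranolactone aldehyde 19 with bromo ketone 23.
4. 19 ⇐ oxa-Michael closure (O4→C8) of the dihydropyran on butenolide 15 ⇐ Nozaki–Hiyama–Kishi coupling (C4–C5) of iodo butenolide 12 with (S)-glyceraldehyde acetonide 14.
5. 12 ⇐ intramolecular Horner–Wadsworth–Emmons reaction; C7 and C9 come from a Sharpless kinetic resolution of trienol 5. Ring order: butenolide → dihydropyran → 12-membered macrocycle → ring A and the ten-membered ring together.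

Key step: step 18

Remark: locants are briarane locants (C1–C14 ring carbons; C15 methyl on C1; C16 carbon on C5; C17, C18, C19 lactone CH, its methyl and the lactone carbonyl; C20 carboxyl carbon on C11).
Assumption: the 17R configuration (methyl anti to the C9 arm on the lactone) is the thermodynamic one and is reached by base equilibration in step 10.

**Step 1**
Reactants: 1 (E)-4,4-dimethoxybut-2-enal; 2 ethyltriphenylphosphonium bromide
Product: 4 (2E,4Z)-5-iodohexa-2,4-dienal, via (2E,4Z)-5-iodo-1,1-dimethoxyhexa-2,4-diene 3 (not isolated)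
Conditions: 2, n-BuLi, THF, −78 °C; I2; NaN(SiMe3)2, −20 °C; 1, −78 °C; then 1 M HCl, THF, 0 °C
Reagents that add atoms: iodine (II); water (O)
Why: Stork–Zhao iodo-Wittig olefination should give the (Z)-2-iodoalkene (iodine cis to the chain) under kinetic control without touching the E-enal alkene, and mild acid should then unmask the aldehyde.

**Step 2**
Reactants: 4 (2E,4Z)-5-iodohexa-2,4-dienal
Product: 5 rac-(4E,6Z)-7-iodoocta-1,4,6-trien-3-ol
Conditions: CH2=CHMgBr, THF, −78 °C; aq NH4Cl
Reagents that add atoms: vinylmagnesium bromide (C=C[Mg]Br)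
Why: Grignard 1,2-addition to the dienal should give the racemic C9 carbinol that is resolved in the next step.

**Step 3**
Reactants: 5 rac-(4E,6Z)-7-iodoocta-1,4,6-trien-3-ol
Product: 6 (1S)-1-[(2S,3S)-3-[(1Z)-2-iodoprop-1-en-1-yl]oxiran-2-yl]prop-2-en-1-ol
Conditions: Ti(OiPr)4 (1.0 equiv), L-(+)-diisopropyl tartrate (1.2 equiv), t-BuOOH (0.55 equiv), 4 Å MS, CH2Cl2, −20 °C
Reagents that add atoms: tert-butyl hydroperoxide (CC(C)(C)OO)
Why: Sharpless kinetic resolution should epoxidise only the (S)-carbinol, at its E-disubstituted C7=C8 alkene (vinyl and iodoalkene react far more slowly), giving the erythro epoxy alcohol and so fixing C9, C8 and C7 by reagent control; the (R)-alcohol stays behind, so at most half of 5 is used.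

**Step 4**
Reactants: 6
Product: 7 tert-butyl{[(1S)-1-[(2R,3S)-3-[(1Z)-2-iodoprop-1-en-1-yl]oxiran-2-yl]prop-2-en-1-yl]oxy}dimethylsilane
Conditions: t-BuMe2SiCl, imidazole, DMF, 0 to 25 °C
Reagents that add atoms: tert-butyldimethylsilyl chloride (CC(C)(C)[Si](C)(C)Cl)
Why: silylation marks O9 before the two other oxygens appear, which is what later tells O9 apart from O7 and O8.

**Step 5**
Reactants: 7
Product: 8 (3S,4S,5R,6Z)-5-bromo-3-[(tert-butyldimethylsilyl)oxy]-7-iodoocta-1,6-dien-4-ol
Conditions: LiBr, AcOH, THF, 0 °C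
Reagents that add atoms: lithium bromide ([Li+].[Br-])
Why: acid-assisted SN2 opening of the vinyl epoxide by bromide should occur at the allylic carbon C7 with inversion (C8 is not allylic and is deactivated by the neighbouring silyloxy carbon), leaving C8–OH as the only free hydroxyl.

**Step 6**
Reactants: 8
Product: 9 (3S,5R,6Z)-5-bromo-3-[(tert-butyldimethylsilyl)oxy]-7-iodoocta-1,6-dien-4-one
Conditions: Dess–Martin periodinane, NaHCO3, CH2Cl2, 0 °C
Reagents that add atoms: none
Why: buffered Dess–Martin oxidation should give the α-bromo ketone without enolising the doubly activated C7 and C9 positions.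

**Step 7**
Reactants: 9; 10 2-(diethoxyphosphoryl)propanoic acid
Product: 12 (5S)-4-[(1S)-1-[(tert-butyldimethylsilyl)oxy]prop-2-en-1-yl]-5-[(1Z)-2-iodoprop-1-en-1-yl]-3-methylfuran-2(5H)-one, via (3S,5S,6Z)-3-[(tert-butyldimethylsilyl)oxy]-7-iodo-4-oxoocta-1,6-dien-5-yl 2-(diethoxyphosphoryl)propanoate 11 (not isolated)
Conditions: Cs2CO3, DMF, 0 to 25 °C
Reagents that add atoms: none
Why: carboxylate SN2 displacement of the α-keto bromide inverts C7 a second time (net retention relative to the epoxide oxygen, which is the C7–O configuration of the target), and intramolecular Horner–Wadsworth–Emmons olefination of the C8 ketone should then close the butenolide.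

**Step 8**
Reactants: 13 (R)-(2,2-dimethyl-1,3-dioxolan-4-yl)methanol
Product: 14 (S)-2,2-dimethyl-1,3-dioxolane-4-carbaldehyde
Conditions: TEMPO (10 mol%), PhI(OAc)2, CH2Cl2, 25 °C; used without storage
Reagents that add atoms: none
Why: TEMPO/PhI(OAc)2 oxidation of the primary alcohol should give the configurationally intact aldehyde that supplies C2–C4 and the C3 stereocentre.

**Step 9**
Reactants: 12; 14
Product: 15 (5S)-4-[(1S)-1-[(tert-butyldimethylsilyl)oxy]prop-2-en-1-yl]-5-[(1Z,3R)-3-[(4S)-2,2-dimethyl-1,3-dioxolan-4-yl]-3-hydroxy-2-methylprop-1-en-1-yl]-3-methylfuran-2(5H)-one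
Conditions: CrCl2 (4 equiv), NiCl2 (2 mol%), DMSO, 25 °C
Reagents that add atoms: none
Why: Nozaki–Hiyama–Kishi coupling should add the alkenylchromium species to the aldehyde only, with retention of the Z geometry (C4 cis to C7), and Felkin–Anh approach anti to the dioxolane C–O bond should give the 3,4-anti alcohol (4R).

**Step 10**
Reactants: 15
Product: 16 cis-fused dihydropyran γ-lactone with the 4,8-ether bridge, (4S)-2,2-dimethyl-1,3-dioxolan-4-yl on C4 and (1S)-1-[(tert-butyldimethylsilyl)oxy]prop-2-en-1-yl on C8 (3S,4R,7S,8S,9S,17R)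
Conditions: KOt-Bu (0.1 equiv), THF, −40 to 0 °C; AcOH quench
Reagents that add atoms: none
Why: intramolecular oxa-Michael addition (6-exo-trig) of the C4 alkoxide to C8 of the butenolide is held in place by the Z alkene; the oxygen can reach only the butenolide face that carries C6, so C8 follows from C7 and the lactone ends cis-fused, and C17 should equilibrate to the methyl-anti-to-C9 isomer.

**Step 11**
Reactants: 16
Product: 17 pyranolactone 3,2-diol (C4 carries (1S)-1,2-dihydroxyethyl)
Conditions: AcOH/H2O/THF (3:1:1), 40 °C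
Reagents that add atoms: none
Why: the terminal acetonide should hydrolyse selectively while the hindered secondary silyl ether and the lactone survive.

**Step 12**
Reactants: 17
Product: 18 pyranolactone 3,2-bis(triethylsilyl) ether
Conditions: Et3SiCl, imidazole, DMAP (cat.), CH2Cl2, 0 to 25 °C
Reagents that add atoms: triethylsilyl chloride (CC[Si](Cl)(CC)CC)
Why: bis-silylation protects O3 and prepares the primary ether for direct oxidation.

**Step 13**
Reactants: 18
Product: 19 pyranolactone C2 aldehyde (3-O-triethylsilyl, 9-O-tert-butyldimethylsilyl)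
Conditions: (COCl)2, DMSO, CH2Cl2, −78 to −40 °C; Et3N, −78 °C
Reagents that add atoms: none
Why: Swern conditions should cleave and oxidise only the primary triethylsilyl ether, and the low temperature should avoid epimerisation at C3 and β-elimination of the pyran oxygen.

**Step 14**
Reactants: 20 4-bromo-2-methylbut-1-ene; 21 rac-2-bromo-N-methoxy-N-methylpropanamide
Product: 23 rac-2-bromo-6-methylhept-6-en-3-one, via (3-methylbut-3-en-1-yl)magnesium bromide 22 (not isolated)
Conditions: 20, Mg, THF, 25 °C; then 21, THF, −78 °C; aq NH4Cl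
Reagents that add atoms: none
Why: Grignard addition to the Weinreb amide should stop at the ketone through the chelated tetrahedral intermediate, and at −78 °C the α-bromide survives.

**Step 15**
Reactants: 19; 23
Product: 24 open-chain β-hydroxy ketone (C2–OH, C14 ketone; mixture at C1 and C2)
Conditions: SmI2 (2.2 equiv), THF, −78 °C
Reagents that add atoms: none
Why: SmI2-mediated Reformatsky-type aldol addition uses the regiodefined samarium enolate from the α-bromo ketone, so C1 (not C13) bonds to C2; the new C1 and C2 centres need no control because C2 is oxidised in step 17 and C1 becomes planar in step 18.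

**Step 16**
Reactants: 24
Product: 25 12-membered macrocyclic β-hydroxy ketone with the C10=C11 alkene (C20 methyl on C11)
Conditions: second-generation Hoveyda–Grubbs catalyst (10 mol%), toluene (1 mM), 80 °C, argon sparge
Reagents that add atoms: none
Why: ring-closing metathesis between the C10 vinyl group and the 1,1-disubstituted C11 alkene should close the ring with loss of ethene, the trisubstituted C5=C6 ring alkene being inert; the E isomer is expected to predominate.

**Step 17**
Reactants: 25
Product: 26 macrocyclic 2-methyl-1,3-diketone (C2 and C14 ketones; C1 epimers interconvert through the enol)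
Conditions: Dess–Martin periodinane, NaHCO3, CH2Cl2, 0 to 25 °C
Reagents that add atoms: none
Why: Dess–Martin oxidation of the β-hydroxy ketone converges all aldol diastereomers into one diketone.

**Step 18**
Reactants: 26
Product: 27 tetracyclic 2,14-diketone with the C1–C10 bond and the exocyclic C11=C20 alkene (1R,10S)
Conditions: Mn(OAc)3·2H2O (2.2 equiv), Cu(OAc)2·H2O (0.5 equiv), KOAc, degassed AcOH, 25 °C
Reagents that add atoms: none
Why: Mn(OAc)3 forms the manganese enolate of the diketone and oxidises it to the electrophilic C1 radical, which adds across the ring to C10, the less substituted end of the C10=C11 alkene; the tertiary C11 radical is then oxidised by Cu(OAc)2 and loses a C20 hydrogen to give the exocyclic alkene. The closest known reaction type is the oxidative radical cyclisation of unsaturated 2-alkyl-1,3-dicarbonyl compounds with trivalent manganese and divalent copper acetates, and transannular radical cyclisations of macrocycles are established. The one bond closes ring A in 6-endo-trig mode (favoured over 5-exo because the C14 carbonyl lies inside the forming ring and C11 is fully substituted) and, in the same event, the oxocane and hence the ten-membered carbocycle in transannular 8-exo-trig mode. C1 is set by a chair-like transition state with the C2 acyl arm equatorial and the methyl axial, which gives the trans ring fusion. C10 is set by C9: the short tether through C8 forces C8 gauche to the incoming C1, and of the two such rotamers the one with the C9–O bond in the alkene plane (inside alkoxy, preferred for electrophilic attack) leads to 10S. The step needs regioselectivity (C10 over C11, exocyclic over endocyclic alkene) and face selectivity; the first rests on the substitution pattern and on the preference of copper-mediated oxidative elimination for the less substituted alkene, the second on the rigid cis-2,6-bridged pyranolactone that holds C3 and C9 on one face.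

**Step 19**
Reactants: 27
Product: 28 14α-hydroxy 2-ketone
Conditions: LiBH(s-Bu)3 (1.1 equiv), THF, −78 °C; aq NH4Cl
Reagents that add atoms: none
Why: the ring-A ketone C14 is the less hindered carbonyl, and equatorial attack by the bulky hydride should give the axial alcohol anti to the C15 methyl, as with 4,4-dimethyl-3-keto steroids.

**Step 20**
Reactants: 28
Product: 29 2β,14α-diol
Conditions: Me4NBH(OAc)3 (5 equiv), MeCN/AcOH (1:1), −30 to 0 °C
Reagents that add atoms: none
Why: Evans–Saksena reduction delivers hydride from the C14 alkoxyborohydride through a six-membered transition state and should give the 1,3-anti diol, which is the C2/C14 relationship of the target.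

**Step 21**
Reactants: 29
Product: 30 2,3,9,14-tetraol
Conditions: HF·pyridine, pyridine, THF, 0 to 25 °C
Reagents that add atoms: none
Why: fluoride under mildly acidic conditions should remove both silyl ethers without opening the pyran by retro-oxa-Michael reaction.

**Step 22**
Reactants: 30
Product: 31 2,3,9,14-tetraacetate
Conditions: Ac2O, DMAP, pyridine, 40 °C
Reagents that add atoms: acetic anhydride (CC(=O)OC(C)=O)
Why: all four hydroxyls are acetylated while C11 is still an alkene carbon, so no tertiary or primary hydroxyl has to be spared.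

**Step 23**
Reactants: 31
Product: 32 11α,20-diol tetraacetate
Conditions: OsO4 (5 mol%), 4-methylmorpholine N-oxide, acetone/H2O, 0 to 25 °C
Reagents that add atoms: 4-methylmorpholine N-oxide (C[N+]1([O-])CCOCC1); water (O)
Why: Upjohn dihydroxylation should take the exocyclic 1,1-disubstituted alkene in preference to the hindered, electron-poor C5=C6 alkene, and approach along the equatorial direction (the axial face is blocked by the syn-axial C15 methyl) puts the C11 hydroxyl α and C20 β.

**Step 24**
Reactants: 32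
Product: 33 11-hydroxy-20-oic acid tetraacetate
Conditions: TEMPO (10 mol%), NaClO2 (2 equiv), NaOCl (5 mol%), MeCN/phosphate buffer pH 6.7, 35 °C
Reagents that add atoms: sodium chlorite ([Na+].[O-]Cl=O)
Why: TEMPO/chlorite oxidation should take the primary alcohol to the acid at near-neutral pH, leaving the tertiary alcohol, the acetates and the lactone intact.

**Step 25**
Reactants: 33
Product: 34 CNP0186125.1
Conditions: N-chlorosuccinimide (1.1 equiv), Yb(OTf)3 (10 mol%), Me3SiCl (10 mol%), CH2Cl2/THF, 0 °C
Reagents that add atoms: N-chlorosuccinimide (O=C1CCC(=O)N1Cl)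
Why: ene-type allylic chlorination of the trisubstituted C5=C6 alkene puts chlorine on C6 and moves the double bond to C5=C16 (loss of the bridgehead C4 hydrogen is disfavoured); chlorine should enter from the pyran face opposite the five-carbon C3–C2–C1–C10–C9 bridge, giving 6S.

**Compound list**

1 | (E)-4,4-dimethoxybut-2-enal | COC(OC)/C=C/C=O | starting material
2 | ethyltriphenylphosphonium bromide | CC[P+](c1ccccc1)(c1ccccc1)c1ccccc1.[Br-] | starting material
3 | (2E,4Z)-5-iodo-1,1-dimethoxyhexa-2,4-diene | COC(OC)/C=C/C=C(\I)C | intermediate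
4 | (2E,4Z)-5-iodohexa-2,4-dienal | O=C/C=C/C=C(\I)C | intermediate
5 | rac-(4E,6Z)-7-iodoocta-1,4,6-trien-3-ol | C=CC(O)/C=C/C=C(\I)C | intermediate
6 | (1S)-1-[(2S,3S)-3-[(1Z)-2-iodoprop-1-en-1-yl]oxiran-2-yl]prop-2-en-1-ol | C=C[C@H](O)[C@@H]1O[C@H]1/C=C(\I)C | intermediate
7 | tert-butyl{[(1S)-1-[(2R,3S)-3-[(1Z)-2-iodoprop-1-en-1-yl]oxiran-2-yl]prop-2-en-1-yl]oxy}dimethylsilane | C=C[C@H](O[Si](C)(C)C(C)(C)C)[C@@H]1O[C@H]1/C=C(\I)C | intermediate
8 | (3S,4S,5R,6Z)-5-bromo-3-[(tert-butyldimethylsilyl)oxy]-7-iodoocta-1,6-dien-4-ol | C=C[C@H](O[Si](C)(C)C(C)(C)C)[C@H](O)[C@H](Br)/C=C(\I)C | intermediate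
9 | (3S,5R,6Z)-5-bromo-3-[(tert-butyldimethylsilyl)oxy]-7-iodoocta-1,6-dien-4-one | C=C[C@H](O[Si](C)(C)C(C)(C)C)C(=O)[C@H](Br)/C=C(\I)C | intermediate
10 | 2-(diethoxyphosphoryl)propanoic acid | CCOP(=O)(OCC)C(C)C(=O)O | starting material
11 | (3S,5S,6Z)-3-[(tert-butyldimethylsilyl)oxy]-7-iodo-4-oxoocta-1,6-dien-5-yl 2-(diethoxyphosphoryl)propanoate | C=C[C@H](O[Si](C)(C)C(C)(C)C)C(=O)[C@@H](OC(=O)C(C)P(=O)(OCC)OCC)/C=C(\I)C | intermediate
12 | (5S)-4-[(1S)-1-[(tert-butyldimethylsilyl)oxy]prop-2-en-1-yl]-5-[(1Z)-2-iodoprop-1-en-1-yl]-3-methylfuran-2(5H)-one | C=C[C@H](O[Si](C)(C)C(C)(C)C)C1=C(C)C(=O)O[C@H]1/C=C(\I)C | intermediate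
13 | (R)-(2,2-dimethyl-1,3-dioxolan-4-yl)methanol | OC[C@@H]1COC(C)(C)O1 | starting material
14 | (S)-2,2-dimethyl-1,3-dioxolane-4-carbaldehyde | O=C[C@@H]1COC(C)(C)O1 | intermediate
15 | (5S)-4-[(1S)-1-[(tert-butyldimethylsilyl)oxy]prop-2-en-1-yl]-5-[(1Z,3R)-3-[(4S)-2,2-dimethyl-1,3-dioxolan-4-yl]-3-hydroxy-2-methylprop-1-en-1-yl]-3-methylfuran-2(5H)-one | C=C[C@H](O[Si](C)(C)C(C)(C)C)C1=C(C)C(=O)O[C@H]1/C=C(C)\[C@@H](O)[C@@H]1COC(C)(C)O1 | intermediate
16 | 4,8-ether-bridged pyranolactone acetonide (3S,4R,7S,8S,9S,17R) | CC=1[C@H]([C@@H]2COC(C)(C)O2)O[C@]3([C@@H](C)C(=O)O[C@H]3C=1)[C@@H](O[Si](C)(C)C(C)(C)C)C=C | intermediate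
17 | pyranolactone 3,2-diol (stereocentres as in 16) | CC=1[C@H]([C@@H](O)CO)O[C@]3([C@@H](C)C(=O)O[C@H]3C=1)[C@@H](O[Si](C)(C)C(C)(C)C)C=C | intermediate
18 | pyranolactone 3,2-bis(triethylsilyl) ether | CC=1[C@H]([C@@H](O[Si](CC)(CC)CC)CO[Si](CC)(CC)CC)O[C@]3([C@@H](C)C(=O)O[C@H]3C=1)[C@@H](O[Si](C)(C)C(C)(C)C)C=C | intermediate
19 | pyranolactone C2 aldehyde | CC=1[C@H]([C@@H](O[Si](CC)(CC)CC)C=O)O[C@]3([C@@H](C)C(=O)O[C@H]3C=1)[C@@H](O[Si](C)(C)C(C)(C)C)C=C | intermediate
20 | 4-bromo-2-methylbut-1-ene | C=C(C)CCBr | starting material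
21 | rac-2-bromo-N-methoxy-N-methylpropanamide | CC(Br)C(=O)N(C)OC | starting material
22 | (3-methylbut-3-en-1-yl)magnesium bromide | C=C(C)CC[Mg]Br | intermediate
23 | rac-2-bromo-6-methylhept-6-en-3-one | CC(Br)C(=O)CCC(C)=C | intermediate
24 | open-chain β-hydroxy ketone (mixture at C1 and C2) | CC=1[C@H]([C@@H](O[Si](CC)(CC)CC)C(O)C(C)C(=O)CCC(C)=C)O[C@]3([C@@H](C)C(=O)O[C@H]3C=1)[C@@H](O[Si](C)(C)C(C)(C)C)C=C | intermediate
25 | 12-membered macrocyclic β-hydroxy ketone (mixture at C1 and C2) | CC=1[C@H]2O[C@]3([C@@H](C)C(=O)O[C@H]3C=1)[C@@H](O[Si](C)(C)C(C)(C)C)C=C(C)CCC(=O)C(C)C(O)[C@@H]2O[Si](CC)(CC)CC | intermediate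
26 | macrocyclic 2-methyl-1,3-diketone | CC=1[C@H]2O[C@]3([C@@H](C)C(=O)O[C@H]3C=1)[C@@H](O[Si](C)(C)C(C)(C)C)C=C(C)CCC(=O)C(C)C(=O)[C@@H]2O[Si](CC)(CC)CC | intermediate
27 | tetracyclic 2,14-diketone with exocyclic C11=C20 alkene (1R,10S) | CC=1[C@H]2O[C@]3([C@@H](C)C(=O)O[C@H]3C=1)[C@@H](O[Si](C)(C)C(C)(C)C)[C@@H]1[C@](C)(C(=O)CCC1=C)C(=O)[C@@H]2O[Si](CC)(CC)CC | intermediate
28 | 14α-hydroxy 2-ketone | CC=1[C@H]2O[C@]3([C@@H](C)C(=O)O[C@H]3C=1)[C@@H](O[Si](C)(C)C(C)(C)C)[C@@H]1[C@](C)([C@@H](O)CCC1=C)C(=O)[C@@H]2O[Si](CC)(CC)CC | intermediate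
29 | 2β,14α-diol | CC=1[C@H]2O[C@]3([C@@H](C)C(=O)O[C@H]3C=1)[C@@H](O[Si](C)(C)C(C)(C)C)[C@@H]1[C@](C)([C@@H](O)CCC1=C)[C@@H](O)[C@@H]2O[Si](CC)(CC)CC | intermediate
30 | 2,3,9,14-tetraol | CC=1[C@H]2O[C@]3([C@@H](C)C(=O)O[C@H]3C=1)[C@@H](O)[C@@H]1[C@](C)([C@@H](O)CCC1=C)[C@@H](O)[C@@H]2O | intermediate
31 | 2,3,9,14-tetraacetate | CC=1[C@H]2O[C@]3([C@@H](C)C(=O)O[C@H]3C=1)[C@@H](OC(C)=O)[C@@H]1[C@](C)([C@@H](OC(C)=O)CCC1=C)[C@@H](OC(C)=O)[C@@H]2OC(C)=O | intermediate
32 | 11α,20-diol tetraacetate | CC=1[C@H]2O[C@]3([C@@H](C)C(=O)O[C@H]3C=1)[C@@H](OC(C)=O)[C@@H]1[C@](C)([C@@H](OC(C)=O)CC[C@]1(O)CO)[C@@H](OC(C)=O)[C@@H]2OC(C)=O | intermediate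
33 | 11-hydroxy-20-oic acid tetraacetate | CC=1[C@H]2O[C@]3([C@@H](C)C(=O)O[C@H]3C=1)[C@@H](OC(C)=O)[C@@H]1[C@](C)([C@@H](OC(C)=O)CC[C@]1(O)C(=O)O)[C@@H](OC(C)=O)[C@@H]2OC(C)=O | intermediate
34 | CNP0186125.1 | C=C1[C@H]2O[C@]3([C@@H](C)C(=O)O[C@H]3[C@H]1Cl)[C@@H](OC(C)=O)[C@@H]1[C@](C)([C@@H](OC(C)=O)CC[C@]1(O)C(=O)O)[C@@H](OC(C)=O)[C@@H]2OC(C)=O | target

**Step count and risks**

Total step count: 25. Longest linear sequence: 23 steps (steps 1–7, 9–13, 15–25).

Steps most likely to fail:

Step 18. The transannular cyclisation may suffer from poor facial selectivity at C1 and C10, from competing 5-exo closure, or from oxidative elimination toward the ring (endocyclic alkene) instead of toward C20. The fallback sets out from diketone 26 and separates radical generation, ring closure and alkene formation. Selenenylation at C1 (PhSeCl, pyridine, CH2Cl2, 0 °C) should give the 1-(phenylselanyl) macrocyclic diketone F1. Sunlamp irradiation in benzene should bring about phenylselanyl group-transfer radical cyclisation to the 11-(phenylselanyl) tetracyclic diketone F2. Oxidation (H2O2, pyridine, CH2Cl2, 0 °C) and syn-elimination of the selenoxide toward the C20 methyl lead back to the route at 27.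

Step 16. Ring closure may be outrun by oligomerisation, or may not start at all because both olefins are hindered and the product alkene is trisubstituted. The fallback sets out from bis-silyl ether 18 and moves the macrocyclisation to the C1–C2 bond. Cross-metathesis with a large excess of bromo ketone 23 (second-generation Grubbs catalyst, CH2Cl2, 40 °C) should give the open-chain C10=C11 bromo ketone bis(triethylsilyl) ether F3. Swern oxidation of its primary triethylsilyl ether should give the open-chain bromo keto aldehyde F4. SmI2 (THF, high dilution, −78 °C) should then close the 12-membered ring by intramolecular Reformatsky reaction, returning to the route at 25.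

Step 25. The C5=C6 alkene carries two allylic oxygens and may be too electron-poor for the chlorinating agent, and chlorine delivery may show poor facial selectivity. The fallback sets out from hydroxy acid 33 and brings in oxygen first. Allylic oxidation of the C16 methyl (SeO2 cat., t-BuOOH, CH2Cl2, 25 °C) should give the 16-hydroxy Δ5 hydroxy acid F5. SOCl2 in Et2O at 0 °C, followed by aqueous work-up, should convert its chlorosulfite by SNi′ rearrangement into the C6 chloride with the C5=C16 alkene, which is the target 34.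

**Further compounds**

F1 | step 18 | 1-(phenylselanyl) macrocyclic diketone | CC=1[C@H]2O[C@]3([C@@H](C)C(=O)O[C@H]3C=1)[C@@H](O[Si](C)(C)C(C)(C)C)C=C(C)CCC(=O)C(C)([Se]c4ccccc4)C(=O)[C@@H]2O[Si](CC)(CC)CC
F2 | step 18 | 11-(phenylselanyl) tetracyclic diketone | CC=1[C@H]2O[C@]3([C@@H](C)C(=O)O[C@H]3C=1)[C@@H](O[Si](C)(C)C(C)(C)C)[C@@H]1[C@](C)(C(=O)CCC1(C)[Se]c4ccccc4)C(=O)[C@@H]2O[Si](CC)(CC)CC
F3 | step 16 | open-chain C10=C11 bromo ketone bis(triethylsilyl) ether | CC=1[C@H]([C@@H](O[Si](CC)(CC)CC)CO[Si](CC)(CC)CC)O[C@]3([C@@H](C)C(=O)O[C@H]3C=1)[C@@H](O[Si](C)(C)C(C)(C)C)C=C(C)CCC(=O)C(C)Br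
F4 | step 16 | open-chain bromo keto aldehyde | CC=1[C@H]([C@@H](O[Si](CC)(CC)CC)C=O)O[C@]3([C@@H](C)C(=O)O[C@H]3C=1)[C@@H](O[Si](C)(C)C(C)(C)C)C=C(C)CCC(=O)C(C)Br
F5 | step 25 | 16-hydroxy Δ5 hydroxy acid | OCC=1[C@H]2O[C@]3([C@@H](C)C(=O)O[C@H]3C=1)[C@@H](OC(C)=O)[C@@H]1[C@](C)([C@@H](OC(C)=O)CC[C@]1(O)C(=O)O)[C@@H](OC(C)=O)[C@@H]2OC(C)=O
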